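The runs come from a simulation for substances that don't exist, and the scatter is random.

**Split first.** At 3.00 d the south-west run holds 3.04 parts Q per part X, and the south-east run holds 7.97.

| flask | D | remark | time |
|---|---|---|---|
| south-west | 0.034 M | run made earlier |  |
| south-east | 0.075 M | run made earlier |  |
| flask | 0.050 M |  | 4.0 d |

| run | time / d | D / % | Q / % | X / % | G / % |
|---|---|---|---|---|---|
| south-west | 0.250 | 15.1 | 16.6 | 2.9 | 65.9 |
| south-west | 0.625 | 12.2 | 30.0 | 6.4 | 53.2 |
| south-west | 1.25 | 8.1 | 41.7 | 10.4 | 39.4 |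
| south-west | 3.00 | 4.9 | 55.6 | 18.3 | 21.0 |
| south-east | 0.417 | 14.4 | 45.3 | 3.1 | 36.3 |
| south-east | 1.04 | 8.1 | 65.7 | 5.4 | 21.6 |
| south-east | 2.08 | 4.3 | 74.4 | 8.6 | 12.5 |
| south-east | 3.00 | 3.8 | 78.9 | 9.9 | 9.0 |

(each reading ± 0.5 percentage points)

- percentages count the D that a species holds: one Q counts as two

- the largest share of what was charged as D, at 4.0 d belongs to (D / G / Q / X)
- the largest share itself, whichever of these holds it, in percent of the D charged

**Two amounts.** Watch Q and X. The four shares of the south-west run sum to 99.8% at 3.00 d, so count what has left D and G as Q or X. Let S, the selectivity factor, be Q over X at one time, and c the charge of D. The two runs give 1.22 for n, the power of c that S follows at 3.00 d.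

**My reckoning.** For the flask, n gives S = 4.86 at 3.00 d. Take that S for 4.0 d as well, as an estimate, so Q takes 82.9% of what has left D and G. The two runs keep on average 19.4% as D plus G at 3.00 d. Hold that for the flask at 4.0 d, and Q comes to 66.9%.

**The forecast.** It named Q at 74%, from 70% to 77%, higher than my figure: “Q holds the largest share.”

**The flask.** It gives Q at 71.1%, above my figure. Q takes 81.9% of Q plus X, against my 82.9%, while D plus G stand at 13.1%, less than I allowed. Its S at 4.0 d is 4.52.

    D ⇌ G + J (K = 0.110 M, k = 0.0170 min⁻¹)
    D + G → Q (k = 0.0460 M⁻¹ min⁻¹)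
    G → X (k = 1.10 × 10⁻⁴ min⁻¹)

**A thinner charge.** Carry that S down by n, as an estimate, to the neighbour charged with 0.013 M: S = 0.875, less than one, so X should pass Q. At 4.0 d that neighbour holds Q 25.8% and X 35.4%, a ratio of 0.729.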